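**Plan**

- Retrosynthesis: the four phenols are first masked as methyl ethers; the C2–C3 and C12–C13 bonds of the tetradecane chain are then cut together. This leaves two 3,5-dimethoxystyrene units (C1–C2 and C13–C14 with their benzene rings) and a decane-1,10-diyl unit.
- Enabling feature: the ten methylenes C3–C12 are the carbon chain of dodecanedioic acid without its two carboxyl carbons. C1 and C14 are benzylic to the two benzene rings, so a radical that arrives at C2 or C13 ends up stabilised on C1 or C14.
- Forward order: the diacid is activated as its bis(N-acyloxyphthalimide), the aldehyde is methylenated, the chain is joined at both ends in one flask by decarboxylative radical hydroalkylation, and the methyl ethers are removed last.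
- Rings and stereochemistry: both benzene rings are bought and no ring is formed. The target has no stereocentre and no stereogenic alkene, so nothing has to be controlled.

Key step: step 3

Remark: bisnorstriatol is achiral, so "single enantiomer" is read as the one constitution drawn; no stereochemical descriptor applies to any compound of the route.

**Route**

Step 1
Reactants: 1 dodecanedioic acid; 2 N-hydroxyphthalimide
Product: 4 bis(1,3-dioxoisoindolin-2-yl) dodecanedioate, via mono-ester acid 3 (not isolated)
Conditions: 2 (2.2 equiv), DIC (2.2 equiv), DMAP (10 mol %), CH2Cl2/THF, 0 °C → rt; urea filtered off, product crystallised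
Reagents that add atoms: none
Why: Steglich-type carbodiimide esterification, in which DIC turns each carboxyl group into an O-acylisourea and DMAP relays the acyl group to the N–OH of 2; the unbranched diacid has no competing function, so both ends should be acylated.

Step 2
Reactants: 5 3,5-dimethoxybenzaldehyde
Product: 6 3,5-dimethoxystyrene
Conditions: Ph3PCH3Br (1.3 equiv), KOtBu (1.3 equiv), THF, 0 °C → rt; product kept cold and used promptly
Reagents that add atoms: methyltriphenylphosphonium bromide, C[P+](c1ccccc1)(c1ccccc1)c1ccccc1.[Br-]
Why: Wittig methylenation of a non-enolisable aromatic aldehyde with the unstabilised ylide is dependable, and aryl methyl ethers are inert to the base.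

Step 3
Reactants: 4 bis(1,3-dioxoisoindolin-2-yl) dodecanedioate; 6 3,5-dimethoxystyrene
Product: 8 1,14-bis(3,5-dimethoxyphenyl)tetradecane, via mono-adduct ester 7 (not isolated)
Conditions: 6 (5 equiv), Ru(bpy)3(PF6)2 (2 mol %), Hantzsch ester (diethyl 1,4-dihydro-2,6-dimethylpyridine-3,5-dicarboxylate, 3 equiv, added in portions), degassed CH2Cl2 (0.1 M in 4), blue LEDs (450 nm), rt
Reagents that add atoms: none
Why: The excited ruthenium catalyst is reductively quenched by the Hantzsch ester, and the resulting Ru(I) passes one electron to an N-acyloxyphthalimide group of 4, whose radical anion expels phthalimide anion and CO2 to leave a primary alkyl radical at the chain end. This nucleophilic radical adds to the unsubstituted CH2 terminus of 6, and the benzylic radical so formed takes a hydrogen atom from the dihydropyridine (or its radical cation) to give mono-adduct 7, whose remaining ester repeats the sequence; the two new bonds are C2–C3 and C12–C13 of the final chain. The closest known reaction type is the photoredox decarboxylative Giese-type hydroalkylation of vinylarenes with redox-active esters, run here twice on one linker. No ring closes and no stereocentre is created. The step needs anti-Markovnikov addition, which the aryl-stabilised benzylic radical ensures, and hydrogen capping in preference to styrene telomerisation or premature reduction of the primary radical; an excess of 6 (fast trapping of the alkyl radical) and an excess of hydrogen donor (quenching of the slowly propagating benzylic radical) should secure this. The ten-methylene spacer keeps the two termini independent, so neither cyclisation nor interference between the ends is expected.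

Step 4
Reactants: 8 1,14-bis(3,5-dimethoxyphenyl)tetradecane
Product: 10 bisnorstriatol, via tetrakis(dibromoboryl) ether 9 (not isolated)
Conditions: BBr3 (8 equiv, 1 M in CH2Cl2), CH2Cl2, −78 °C → rt; then H2O, 0 °C
Reagents that add atoms: none
Why: Lewis-acid cleavage of aryl methyl ethers, in which BBr3 coordinates each ether oxygen and bromide removes the methyl group by SN2; the aryloxydibromoborane groups of 9 are hydrolysed on aqueous work-up, and the saturated chain carries nothing that is acid-sensitive.

**Compound list**

1 | dodecanedioic acid | OC(=O)CCCCCCCCCCC(=O)O | starting material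
2 | N-hydroxyphthalimide | ON1C(=O)c2ccccc2C1=O | starting material
3 | 12-[(1,3-dioxoisoindolin-2-yl)oxy]-12-oxododecanoic acid (mono-ester acid) | OC(=O)CCCCCCCCCCC(=O)ON1C(=O)c2ccccc2C1=O | intermediate
4 | bis(1,3-dioxoisoindolin-2-yl) dodecanedioate | O=C(CCCCCCCCCCC(=O)ON1C(=O)c2ccccc2C1=O)ON1C(=O)c2ccccc2C1=O | intermediate
5 | 3,5-dimethoxybenzaldehyde | COc1cc(C=O)cc(OC)c1 | starting material
6 | 3,5-dimethoxystyrene (1-ethenyl-3,5-dimethoxybenzene) | C=Cc1cc(OC)cc(OC)c1 | intermediate
7 | 1,3-dioxoisoindolin-2-yl 13-(3,5-dimethoxyphenyl)tridecanoate (mono-adduct ester) | COc1cc(OC)cc(CCCCCCCCCCCCC(=O)ON2C(=O)c3ccccc3C2=O)c1 | intermediate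
8 | 1,14-bis(3,5-dimethoxyphenyl)tetradecane | COc1cc(OC)cc(CCCCCCCCCCCCCCc2cc(OC)cc(OC)c2)c1 | intermediate
9 | 1,14-bis[3,5-bis(dibromoboryloxy)phenyl]tetradecane (tetrakis(dibromoboryl) ether) | BrB(Br)Oc1cc(OB(Br)Br)cc(CCCCCCCCCCCCCCc2cc(OB(Br)Br)cc(OB(Br)Br)c2)c1 | intermediate
10 | bisnorstriatol, 5,5'-(tetradecane-1,14-diyl)bis(benzene-1,3-diol) | Oc1cc(O)cc(CCCCCCCCCCCCCCc2cc(O)cc(O)c2)c1 | target

**Step count**

Total steps: 4. Longest linear sequence: 3 (steps 1, 3, 4 from 1; equally steps 2, 3, 4 from 5).

**Steps most likely to fail**

Step 3. The primary radical may be capped by hydrogen before it meets the alkene, the benzylic radical may propagate into further styrene, or the reaction may stall after one end has reacted. Each of these gives mixtures that differ only in chain length or end group. The fallback gives up the radical union and builds the same chain by olefination. It sets out from 5. Commercial 1,12-dibromododecane is heated with triphenylphosphine in acetonitrile to give dodecane-1,12-diylbis(triphenylphosphonium) dibromide F1. Double deprotonation with NaHMDS in THF at 0 °C and a twofold Wittig reaction with two equivalents of 5 should give 1,14-bis(3,5-dimethoxyphenyl)tetradeca-1,13-diene F2 as a mixture of alkene isomers, which does not matter. Hydrogenation over Pd/C in ethyl acetate saturates both alkenes and returns the route at 8.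

Step 4. Cleavage of four ethers on a waxy, poorly soluble substrate may stop at partly methylated phenols, and boron-bound product may be lost at work-up. The fallback changes the protecting group so that the last step is a neutral hydrogenolysis. It sets out from 4. Commercial 3,5-bis(benzyloxy)benzaldehyde is methylenated as in step 2 to give 1,3-bis(benzyloxy)-5-ethenylbenzene F3. This is joined to 4 under the conditions of step 3 to give 1,14-bis[3,5-bis(benzyloxy)phenyl]tetradecane F4. Hydrogenolysis with H2 over Pd/C in ethyl acetate/methanol removes the four benzyl groups and returns the route at 10.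

Step 1. The second acylation may lag, the O-acylisourea may rearrange to an N-acylurea, and the activated ester may hydrolyse during purification. The fallback replaces in-situ carbodiimide activation by an isolated acid chloride. It sets out from 1, which with oxalyl chloride and catalytic DMF in CH2Cl2 should give dodecanedioyl dichloride F5. After evaporation, F5 is treated with 2 and triethylamine in CH2Cl2 at 0 °C, and the route is rejoined at 4.

**Further compounds**

F1 | step 3 | dodecane-1,12-diylbis(triphenylphosphonium) dibromide | C(CCCCCCCCCCC[P+](c1ccccc1)(c1ccccc1)c1ccccc1)[P+](c1ccccc1)(c1ccccc1)c1ccccc1.[Br-].[Br-]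
F2 | step 3 | 1,14-bis(3,5-dimethoxyphenyl)tetradeca-1,13-diene (alkene isomer mixture) | COc1cc(OC)cc(C=CCCCCCCCCCCC=Cc2cc(OC)cc(OC)c2)c1
F3 | step 4 | 1,3-bis(benzyloxy)-5-ethenylbenzene | C=Cc1cc(OCc2ccccc2)cc(OCc2ccccc2)c1
F4 | step 4 | 1,14-bis[3,5-bis(benzyloxy)phenyl]tetradecane | c1ccccc1COc1cc(OCc2ccccc2)cc(CCCCCCCCCCCCCCc2cc(OCc3ccccc3)cc(OCc3ccccc3)c2)c1
F5 | step 1 | dodecanedioyl dichloride | O=C(Cl)CCCCCCCCCCC(=O)Cl
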